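**Assumption:** the SMILES is read as (2S,4S,6S)-2-(4-hydroxy-3-methoxyphenyl)-6-[(1S)-1-hydroxy-2-(4-hydroxyphenyl)ethyl]tetrahydro-2H-pyran-4-ol: aryl and 4-OH cis, the C6 side chain trans to both, the two vicinal C–O centres syn (threo). Simple reagents (BnBr, TMSCl, NBS, borate) are not numbered.

## Retrosynthetic overview

1. Target ⇐ hydrogenolysis of three benzyl ethers ⇐ bulky-hydride reduction of a 2,6-trans tetrahydropyran-4-one (sets the C4 carbinol).
2. 2,6-trans ketone ⇐ rhodium-catalysed conjugate addition of an arylboronic acid (from guaiacol) to a 2-substituted 2,3-dihydro-4H-pyran-4-one (sets the aryl centre trans to the side chain).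
3. Dihydropyranone ⇐ intramolecular oxa-Michael addition/elimination of an acyclic 5-hydroxy-1-methoxy-enone. This is the only ring that is built (both benzene rings are bought); it is closed once, before the arylation.
4. Hydroxy enone ⇐ chelation-controlled Mukaiyama aldol of Danishefsky's diene with an (S)-2-benzyloxy aldehyde from O-benzyl-L-tyrosine (chiral pool gives the side-chain carbinol, the aldol gives the ring C–O centre).
5. Three branches (aldehyde, diene, boronic acid) converge in steps 5 and 10.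

## Route

Step 1
Reactants: 1 O-benzyl-L-tyrosine
Product: 4 (S)-3-[4-(benzyloxy)phenyl]-2-hydroxypropanoic acid, via diazonium carboxylate 2 (not isolated), via alpha-lactone 3 (not isolated)
Conditions: NaNO2, 1 M H2SO4, H2O/1,4-dioxane, 0 °C → rt
Reagents that add atoms: water, O
Why: Nitrous acid deamination (diazotisation) of the alpha-amino acid, in which the diazonium group is displaced first by the neighbouring carboxylate and then by water, so the double SN2 inversion gives the hydroxy acid with overall retention of the (S) centre.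

Step 2
Reactants: 4 (S)-3-[4-(benzyloxy)phenyl]-2-hydroxypropanoic acid
Product: 5 benzyl (S)-2-(benzyloxy)-3-[4-(benzyloxy)phenyl]propanoate
Conditions: BnBr (3 equiv), Ag2O (2 equiv), CH2Cl2, rt, dark
Reagents that add atoms: benzyl bromide, BrCc1ccccc1
Why: Silver-oxide-mediated Williamson-type O-benzylation etherifies the alpha-hydroxyl and esterifies the acid in one operation under non-basic conditions, so the alpha-centre is not enolised and stays (S).

Step 3
Reactants: 5 benzyl (S)-2-(benzyloxy)-3-[4-(benzyloxy)phenyl]propanoate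
Product: 7 (S)-2-(benzyloxy)-3-[4-(benzyloxy)phenyl]propanal, via aluminium hemiacetal 6 (not isolated)
Conditions: i-Bu2AlH (1.1 equiv), PhMe/CH2Cl2, −78 °C; then aq. potassium sodium tartrate (KNaC4H4O6); used crude at once
Reagents that add atoms: none
Why: Partial ester reduction, in which the alpha-benzyloxy group chelates aluminium and keeps the tetrahedral hemiacetal intact at −78 °C, so the aldehyde is released only on work-up and the alpha-centre is not epimerised.

Step 4
Reactants: 8 (E)-4-methoxybut-3-en-2-one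
Product: 9 (E)-1-methoxy-3-(trimethylsilyloxy)buta-1,3-diene (Danishefsky's diene)
Conditions: TMSCl, Et3N, ZnCl2 (cat.), PhMe, 40 °C
Reagents that add atoms: chlorotrimethylsilane, C[Si](C)(C)Cl
Why: Silyl enol ether formation on the methyl ketone gives the 2-silyloxydiene with the (E) enol ether geometry unchanged.

Step 5
Reactants: 7 (S)-2-(benzyloxy)-3-[4-(benzyloxy)phenyl]propanal; 9 (E)-1-methoxy-3-(trimethylsilyloxy)buta-1,3-diene
Product: 10 (1E,5S,6S)-6-(benzyloxy)-7-[4-(benzyloxy)phenyl]-5-hydroxy-1-methoxyhept-1-en-3-one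
Conditions: MgBr2·OEt2 (2 equiv), CH2Cl2, −78 → −20 °C; then sat. aq. NaHCO3
Reagents that add atoms: none
Why: Chelation-controlled Mukaiyama aldol, in which magnesium bridges the aldehyde and alpha-benzyloxy oxygens and the enol silane attacks the face opposite the arylmethyl group (Cram chelate model), setting the new carbinol (5S), syn to the benzyloxy centre.

Step 6
Reactants: 10 (1E,5S,6S)-6-(benzyloxy)-7-[4-(benzyloxy)phenyl]-5-hydroxy-1-methoxyhept-1-en-3-one
Product: 12 (2S)-2-{(1S)-1-(benzyloxy)-2-[4-(benzyloxy)phenyl]ethyl}-2,3-dihydro-4H-pyran-4-one, via 2-methoxytetrahydropyranone adduct 11 (not isolated)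
Conditions: TFA (0.5 equiv), CH2Cl2, 0 °C → rt
Reagents that add atoms: none
Why: Acid-promoted intramolecular oxa-Michael addition (6-endo-trig) of the C5 hydroxyl to the beta-methoxy enone closes the pyranone ring, and beta-elimination of methanol from the adduct gives the vinylogous ester without touching either stereocentre.

Step 7
Reactants: 13 guaiacol (2-methoxyphenol)
Product: 14 4-bromo-2-methoxyphenol
Conditions: NBS, MeCN, 0 °C → rt
Reagents that add atoms: N-bromosuccinimide, O=C1CCC(=O)N1Br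
Why: Electrophilic aromatic bromination goes para to the free hydroxyl, the stronger of the two donors.

Step 8
Reactants: 14 4-bromo-2-methoxyphenol
Product: 15 1-(benzyloxy)-4-bromo-2-methoxybenzene
Conditions: BnBr, K2CO3, acetone, reflux
Reagents that add atoms: benzyl bromide, BrCc1ccccc1
Why: Williamson ether synthesis on the phenoxide protects the phenol as a benzyl ether that is later removed with the other two.

Step 9
Reactants: 15 1-(benzyloxy)-4-bromo-2-methoxybenzene
Product: 18 [4-(benzyloxy)-3-methoxyphenyl]boronic acid, via aryllithium 16 (not isolated), via lithium aryltriisopropoxyborate 17 (not isolated)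
Conditions: n-BuLi, THF, −78 °C; B(O-i-Pr)3, −78 °C → rt; 1 M HCl
Reagents that add atoms: triisopropyl borate, CC(C)OB(OC(C)C)OC(C)C; water, O
Why: Bromine–lithium exchange followed by electrophilic borylation and hydrolysis of the borate gives the boronic acid at the former C–Br position.

Step 10
Reactants: 12 (2S)-2-{(1S)-1-(benzyloxy)-2-[4-(benzyloxy)phenyl]ethyl}-2,3-dihydro-4H-pyran-4-one; 18 [4-(benzyloxy)-3-methoxyphenyl]boronic acid
Product: 19 (2S,6S)-2-[4-(benzyloxy)-3-methoxyphenyl]-6-{(1S)-1-(benzyloxy)-2-[4-(benzyloxy)phenyl]ethyl}tetrahydro-4H-pyran-4-one (2,6-trans)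
Conditions: [Rh(OH)(cod)]2 (3 mol %; cod = cycloocta-1,5-diene), 18 (2 equiv), 1,4-dioxane/H2O 10:1, 40 °C
Reagents that add atoms: none
Why: Rhodium-catalysed conjugate addition of the arylboronic acid (Hayashi–Miyaura reaction), in which the aryl–rhodium species attacks the enone carbon next to the ring oxygen axially, on the face anti to the pseudo-equatorial side chain, giving the 2,6-trans ketone with the new centre (S).

Step 11
Reactants: 19 (2S,6S)-2-[4-(benzyloxy)-3-methoxyphenyl]-6-{(1S)-1-(benzyloxy)-2-[4-(benzyloxy)phenyl]ethyl}tetrahydro-4H-pyran-4-one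
Product: 20 (2S,4S,6S)-2-[4-(benzyloxy)-3-methoxyphenyl]-6-{(1S)-1-(benzyloxy)-2-[4-(benzyloxy)phenyl]ethyl}tetrahydro-2H-pyran-4-ol
Conditions: LiBH(s-Bu)3 (1.3 equiv), THF, −78 °C; then H2O
Reagents that add atoms: none
Why: Bulky-hydride ketone reduction, in which 19 reacts through the chair with the branched side chain equatorial and the aryl group axial and the hydride enters equatorially on the face away from the axial aryl, so the new hydroxyl is cis to the aryl and trans to the side chain (4S).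

Step 12
Reactants: 20 (2S,4S,6S)-2-[4-(benzyloxy)-3-methoxyphenyl]-6-{(1S)-1-(benzyloxy)-2-[4-(benzyloxy)phenyl]ethyl}tetrahydro-2H-pyran-4-ol
Product: 21 (2S,4S,6S)-2-(4-hydroxy-3-methoxyphenyl)-6-[(1S)-1-hydroxy-2-(4-hydroxyphenyl)ethyl]tetrahydro-2H-pyran-4-ol (target)
Conditions: H2 (1 atm), 10% Pd/C, EtOAc/MeOH, rt, stopped after uptake of 3 equiv
Reagents that add atoms: none
Why: Catalytic hydrogenolysis removes the three O-benzyl groups under neutral conditions, under which the cyclic benzylic C–O bond of the ring is cleaved much more slowly and no stereocentre is affected.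

## Compound list

1 | O-benzyl-L-tyrosine | N[C@@H](Cc1ccc(OCc2ccccc2)cc1)C(=O)O | starting material
2 | (S)-diazonium carboxylate of 1 | [O-]C(=O)[C@@H]([N+]#N)Cc1ccc(OCc2ccccc2)cc1 | intermediate (not isolated)
3 | (R)-3-[4-(benzyloxy)benzyl]oxiran-2-one (alpha-lactone) | O=C1O[C@@H]1Cc1ccc(OCc2ccccc2)cc1 | intermediate (not isolated)
4 | (S)-3-[4-(benzyloxy)phenyl]-2-hydroxypropanoic acid | OC(=O)[C@@H](O)Cc1ccc(OCc2ccccc2)cc1 | intermediate
5 | benzyl (S)-2-(benzyloxy)-3-[4-(benzyloxy)phenyl]propanoate | O=C(OCc1ccccc1)[C@@H](OCc1ccccc1)Cc1ccc(OCc2ccccc2)cc1 | intermediate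
6 | diisobutylaluminium hemiacetal of 5 (hemiacetal carbon unassigned) | CC(C)C[Al](CC(C)C)OC(OCc1ccccc1)[C@@H](OCc1ccccc1)Cc1ccc(OCc2ccccc2)cc1 | intermediate (not isolated)
7 | (S)-2-(benzyloxy)-3-[4-(benzyloxy)phenyl]propanal | O=C[C@@H](OCc1ccccc1)Cc1ccc(OCc2ccccc2)cc1 | intermediate
8 | (E)-4-methoxybut-3-en-2-one | CO/C=C/C(C)=O | starting material
9 | (E)-1-methoxy-3-(trimethylsilyloxy)buta-1,3-diene | CO/C=C/C(=C)O[Si](C)(C)C | intermediate
10 | (1E,5S,6S)-6-(benzyloxy)-7-[4-(benzyloxy)phenyl]-5-hydroxy-1-methoxyhept-1-en-3-one | CO/C=C/C(=O)C[C@@H]([C@@H](OCc1ccccc1)Cc1ccc(OCc2ccccc2)cc1)O | intermediate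
11 | (6S)-6-{(1S)-1-(benzyloxy)-2-[4-(benzyloxy)phenyl]ethyl}-2-methoxytetrahydro-4H-pyran-4-one (both C2 epimers) | COC1CC(=O)C[C@@H]([C@@H](OCc2ccccc2)Cc2ccc(OCc3ccccc3)cc2)O1 | intermediate (not isolated)
12 | (2S)-2-{(1S)-1-(benzyloxy)-2-[4-(benzyloxy)phenyl]ethyl}-2,3-dihydro-4H-pyran-4-one | O=C1C[C@@H]([C@@H](OCc2ccccc2)Cc2ccc(OCc3ccccc3)cc2)OC=C1 | intermediate
13 | guaiacol (2-methoxyphenol) | COc1ccccc1O | starting material
14 | 4-bromo-2-methoxyphenol | COc1cc(Br)ccc1O | intermediate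
15 | 1-(benzyloxy)-4-bromo-2-methoxybenzene | COc1cc(Br)ccc1OCc1ccccc1 | intermediate
16 | [4-(benzyloxy)-3-methoxyphenyl]lithium | COc1cc([Li])ccc1OCc1ccccc1 | intermediate (not isolated)
17 | lithium [4-(benzyloxy)-3-methoxyphenyl]triisopropoxyborate | [Li+].COc1cc([B-](OC(C)C)(OC(C)C)OC(C)C)ccc1OCc1ccccc1 | intermediate (not isolated)
18 | [4-(benzyloxy)-3-methoxyphenyl]boronic acid | COc1cc(B(O)O)ccc1OCc1ccccc1 | intermediate
19 | (2S,6S)-2-[4-(benzyloxy)-3-methoxyphenyl]-6-{(1S)-1-(benzyloxy)-2-[4-(benzyloxy)phenyl]ethyl}tetrahydro-4H-pyran-4-one | COc1cc([C@@H]2CC(=O)C[C@@H]([C@@H](OCc3ccccc3)Cc3ccc(OCc4ccccc4)cc3)O2)ccc1OCc1ccccc1 | intermediate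
20 | (2S,4S,6S)-2-[4-(benzyloxy)-3-methoxyphenyl]-6-{(1S)-1-(benzyloxy)-2-[4-(benzyloxy)phenyl]ethyl}tetrahydro-2H-pyran-4-ol | COc1cc([C@@H]2C[C@H](O)C[C@@H]([C@@H](OCc3ccccc3)Cc3ccc(OCc4ccccc4)cc3)O2)ccc1OCc1ccccc1 | intermediate
21 | (2S,4S,6S)-2-(4-hydroxy-3-methoxyphenyl)-6-[(1S)-1-hydroxy-2-(4-hydroxyphenyl)ethyl]tetrahydro-2H-pyran-4-ol | COc1cc([C@@H]2C[C@H](O)C[C@@H]([C@@H](O)Cc3ccc(O)cc3)O2)ccc1O | target

## Step count and risks

Total step count: 12. Longest linear sequence: 8 (steps 1, 2, 3, 5, 6, 10, 11, 12); the boronic acid branch (steps 7–9) and the diene branch (step 4) join at steps 10 and 5.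

**Step 5 (chelation-controlled aldol).** Aldehyde 7 is configurationally labile and the diene is acid-sensitive, so mixtures of open and cyclised material or an eroded syn:anti ratio are possible. The fallback sets out from 7 and comes back at 12.
- Commercial 4-(trimethylsilyl)but-3-yn-2-one is silylated (TMSOTf, Et3N, Et2O, 0 °C) to trimethyl{[4-(trimethylsilyl)but-1-en-3-yn-2-yl]oxy}silane F1.
- TiCl4 (CH2Cl2, −78 °C), a tighter bidentate chelator, mediates the Mukaiyama aldol of F1 with 7 to the syn beta-hydroxy ynone (5S,6S)-6-(benzyloxy)-7-[4-(benzyloxy)phenyl]-5-hydroxy-1-(trimethylsilyl)hept-1-yn-3-one F2.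
- Brief K2CO3/MeOH at 0 °C removes the alkynyl silyl group to give (5S,6S)-6-(benzyloxy)-7-[4-(benzyloxy)phenyl]-5-hydroxyhept-1-yn-3-one F3.
- AgOTf (10 mol %, CH2Cl2, rt) then closes the ring by a 6-endo-dig oxa-Michael addition, giving 12 directly.

**Step 10 (rhodium-catalysed arylation).** The electron-rich boronic acid can protodeboronate, and the enolate or the product can open by retro-oxa-Michael reaction and re-close to the 2,6-cis isomer. The fallback sets out from 15 and 12 and comes back at 19.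
- Bromide 15 is converted (Mg, THF) into [4-(benzyloxy)-3-methoxyphenyl]magnesium bromide F4.
- Copper-catalysed conjugate addition of F4 to 12 (CuBr·SMe2 20 mol %, TMSCl, THF, −78 °C) follows the same axial, anti trajectory. The enolate is trapped as the trimethylsilyl enol ether of the 2,6-trans ketone F5, which cannot ring-open.
- Buffered desilylation (TBAF/AcOH, THF, 0 °C) gives 19.

**Step 11 (facial selectivity of the reduction).** The outcome depends on which chair of the 2,6-trans ketone reacts, so the C4 epimer may predominate. The fallback sets out from 19 and comes back at 20.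
- The reduction product with the hydroxyl trans to the aryl group, the (2S,4R,6S) epimeric alcohol F6, is collected.
- Mitsunobu reaction (4-nitrobenzoic acid, PPh3, DIAD, THF, 0 °C → rt) inverts it to the (2S,4S,6S) 4-nitrobenzoate F7.
- Methanolysis (K2CO3, MeOH, rt) gives 20.

Further compounds
F1 | step 5 | trimethyl{[4-(trimethylsilyl)but-1-en-3-yn-2-yl]oxy}silane | C=C(O[Si](C)(C)C)C#C[Si](C)(C)C
F2 | step 5 | (5S,6S)-6-(benzyloxy)-7-[4-(benzyloxy)phenyl]-5-hydroxy-1-(trimethylsilyl)hept-1-yn-3-one | C[Si](C)(C)C#CC(=O)C[C@@H]([C@@H](OCc1ccccc1)Cc1ccc(OCc2ccccc2)cc1)O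
F3 | step 5 | (5S,6S)-6-(benzyloxy)-7-[4-(benzyloxy)phenyl]-5-hydroxyhept-1-yn-3-one | C#CC(=O)C[C@@H]([C@@H](OCc1ccccc1)Cc1ccc(OCc2ccccc2)cc1)O
F4 | step 10 | [4-(benzyloxy)-3-methoxyphenyl]magnesium bromide | COc1cc([Mg]Br)ccc1OCc1ccccc1
F5 | step 10 | trimethylsilyl enol ether of 19: {[(2S,6S)-6-[4-(benzyloxy)-3-methoxyphenyl]-2-{(1S)-1-(benzyloxy)-2-[4-(benzyloxy)phenyl]ethyl}-3,6-dihydro-2H-pyran-4-yl]oxy}trimethylsilane | COc1cc([C@@H]2C=C(O[Si](C)(C)C)C[C@@H]([C@@H](OCc3ccccc3)Cc3ccc(OCc4ccccc4)cc3)O2)ccc1OCc1ccccc1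
F6 | step 11 | (2S,4R,6S)-2-[4-(benzyloxy)-3-methoxyphenyl]-6-{(1S)-1-(benzyloxy)-2-[4-(benzyloxy)phenyl]ethyl}tetrahydro-2H-pyran-4-ol | COc1cc([C@@H]2C[C@@H](O)C[C@@H]([C@@H](OCc3ccccc3)Cc3ccc(OCc4ccccc4)cc3)O2)ccc1OCc1ccccc1
F7 | step 11 | (2S,4S,6S)-2-[4-(benzyloxy)-3-methoxyphenyl]-6-{(1S)-1-(benzyloxy)-2-[4-(benzyloxy)phenyl]ethyl}tetrahydro-2H-pyran-4-yl 4-nitrobenzoate | COc1cc([C@@H]2C[C@H](OC(=O)c3ccc(cc3)[N+](=O)[O-])C[C@@H]([C@@H](OCc3ccccc3)Cc3ccc(OCc4ccccc4)cc3)O2)ccc1OCc1ccccc1
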